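**Crossing over.** In the blue run left-handed product reaches 55.7% of the two substrates charged together, more than the left-handed substrate charged, so right-handed substrate has crossed over on the way.

| setting | ochre | blue | flask |
|---|---|---|---|
| left-handed substrate | 0.050 M | 0.050 M | 0.050 M |
| right-handed substrate | 0.050 M | 0.050 M | 0.050 M |
| coupling partner | 1.5 equiv (fed, over 5.0 h) | 2.2 equiv (fed, over 5.0 h) | 3.00 equiv (fed, over 5.0 h) |
| free catalyst | 5 mol% | 5 mol% | 5 mol% |
| impurity | 1.3 mM | 1.3 mM | 1.3 mM |
| remark | run made earlier | run made earlier |  |
| time |  |  | 4.0 d |

| run | time / d | left-handed product / % | right-handed product / % |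
|---|---|---|---|
| ochre | 0.208 | 14.2 | 6.8 |
| ochre | 0.417 | 25.9 | 10.8 |
| ochre | 1.04 | 34.6 | 16.1 |
| ochre | 2.50 | 43.0 | 18.1 |
| blue | 0.333 | 30.3 | 13.1 |
| blue | 0.833 | 43.7 | 19.4 |
| blue | 1.67 | 51.6 | 22.5 |
| blue | 2.50 | 55.7 | 24.5 |

(each reading ± 0.5 percentage points)

- free catalyst is single-handed; left-handed substrate and right-handed substrate are mirror images of each other, charged as a racemate, each of them at the stated concentration
- an excess is the difference of the two amounts in percent of their sum
- an excess is below zero if the other one leads

- left-handed product and right-handed product together, in percent of the left-handed substrate and right-handed substrate charged together, at 4.0 d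
- excess of left-handed product over right-handed product in the product at 4.0 d
- whether the exchange between left-handed substrate and right-handed substrate keeps pace with the reaction: how far the product's excess at 4.0 d gets from its value without exchange to its value with instant exchange (above 80% keeps pace, below 20% hardly takes part, else lags behind)

**Fastest rung.** The blue run's product excess goes from 39.6% at 0.333 d to 38.9% at 2.50 d, and the last of these readings gives 2.27 for the selectivity factor. With the excess this flat, the two substrates count as one pool, and this reckoning expects 38.9% in the flask, with exchange keeping pace.

**Middle rung.** This reckoning works with the fractions left. On the scale of both substrates, the coupling partner charged stands at 0.750 in the ochre run, where it is the limiting reagent, at 1.10 in the blue run and at 1.50 in the flask. The catalyst clock is the logarithm of partner left over substrate left, taken against the charged ratio and divided by the partner's surplus over substrate. It assumes one-for-one use and treats the fed partner as if charged at once. At 2.50 d it reads 2.97 in ochre and 3.14 in blue, despite their different partner charges.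

**Slowest rung.** The blue clock ran at 1.73 d⁻¹ up to 0.833 d. Later readings give 0.881 d⁻¹ in ochre and 1.01 d⁻¹ in blue, slower than at the start. Carried forward at their mean, the clock stands at 4.47, the catalyst clock at the asked time. By this reckoning the flask keeps 3.84% of its substrate, a yield of 96.2%.

**The forecast.** It gives a yield of 94%, below this reckoning, an excess of 39% and the verdict keeps pace: “So exchange keeps pace”.

**The result.** The flask gives a yield of 96.3% and an excess of 38.9%, and exchange keeps pace, 99.8% of the way.

    free catalyst + impurity → spent catalyst (k = 35000 M⁻¹ h⁻¹)
    free catalyst ⇌ dormant form (K = 11.0, k = 0.320 h⁻¹)
    coupling partner + free catalyst + right-handed substrate → free catalyst + right-handed product (k = 2500 M⁻² h⁻¹)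
    coupling partner + free catalyst + left-handed substrate → free catalyst + left-handed product (k = 5700 M⁻² h⁻¹)
    left-handed substrate ⇌ right-handed substrate (k = 18.0 h⁻¹)
    2 free catalyst ⇌ resting dimer, settled at all times (K = 1600 M⁻¹)

**Neighbour flask.** Read back from that yield, the flask's clock stands at 4.52. The neighbour flask is charged with 1.80 equiv of coupling partner, which is 0.900 on the same scale, below substrate. At the reckoned clock of 4.47, the neighbour flask should keep 23.6% of its substrate, a yield of 76.4%. The neighbour flask gives 76.6%.

The data were computed from invented constants, noise included.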